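All runs are calculated with made-up constants; noise was put on by code.

Percent of substrate charged hides what elm and oak share, since oak holds more substrate on the same partner, so I count mono adduct against partner instead.

| setting | elm | oak | flask |
|---|---|---|---|
| substrate | 0.25 M | 0.38 M | 0.25 M |
| partner | 0.25 M | 0.25 M | 0.250 M |
| remark | the very flask that is asked about, followed so far | run made earlier |  |
| time |  |  | 30 min |

- elm (time / min: mono adduct / %): 1.00: 9.2; 2.00: 9.0; 3.00: 8.3; 4.00: 8.3; 5.00: 7.4; 6.00: 7.9
- oak (time / min: mono adduct / %): 2.50: 6.8; 4.00: 6.4; 6.00: 6.8; 10.0: 6.2; 20.0: 6.2; 30.0: 6.5

(readings scatter by 0.3 percentage points)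



- equivalents of partner to substrate, everything else as given, that leave most mono adduct at 30 min
- the amount of mono adduct then, in percent of the substrate charged
- the amount of mono adduct with the amounts as given

Oak reads flat at about 6.48%, and elm reads level from 3.00 min at about 7.97%. Two views of these plateaus stand against each other.

The forecast takes them for a redistribution balance with a constant of 0.022 read from oak. It holds that “the peak is broad”, and it gives 1 equiv, 7% there, and 6.9% for the charges as given.

I assume instead that partner has stopped reacting at each plateau. Divide the rate at which mono adduct gains by the rate at which partner goes, and time drops out. Summed to the plateau, that ratio says how much mono adduct stays per partner charged. Elm, at 1.00 equiv, reads 7.97% and oak, at 0.658 equiv, reads 9.85%; this mono adduct per partner charged is the partner yield.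

A straight line through these two readings loses 5.49% per equivalent from 13.5% at the start of the scale. Mono adduct on substrate is equivalents times yield, so it tops at 1.23 equiv with 8.25%. This is my reckoning, with the scatter of two readings in it, and it differs from the forecast.

The flask tops at 1.33 equiv with 8.19%, and gives 7.76% as charged. The forecast's two amounts hold within their margins, while its equivalents are low by a factor of 1.3. The broad peak it spoke of does show in the flask, which stands 0.43 percentage points below the top at the given charges.

    substrate + partner → mono adduct (k = 0.0560 M⁻¹ s⁻¹)
    substrate + partner → other mono adduct (k = 0.0393 M⁻¹ s⁻¹)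
    partner + mono adduct → double product (k = 0.108 M⁻¹ s⁻¹)
    partner + other mono adduct → double product (k = 0.0185 M⁻¹ s⁻¹)
    partner → decomposed reagent (k = 0.00528 s⁻¹)
    mono adduct ⇌ isomer of the product (K = 2.60, k = 0.0367 s⁻¹)

Partner is the limiting reagent here, with 0% left at 30 min against 36% of substrate. The flask's partner yield comes to 7.76%, beside the 7.97% read from elm. The neighbour with partner cut to 0.062 M sits at 0.248 equiv, where the line gives a yield of 12.1%, and so 3.00% mono adduct on substrate. That neighbour gives 2.94% at 30.0 min, with 80.8% of its substrate still there.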